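**Retrosynthetic overview**
1. Last disconnection: the 7-OH is unmasked from a methoxymethyl (MOM) ether.
2. Key disconnection: the bond between C4 of the dimethylpyran ring (ring D) and C4a (C5' of ring B) is opened to the isomeric aryl 1,1-dimethylpropargyl ether. Forward, gold catalysis closes ring D by 6-endo-dig intramolecular hydroarylation, a C–H alkenylation with no prefunctionalised carbon, in which the π-acid makes the normally nucleophilic alkyne terminus the electrophile.
3. Enabling feature: in ring B the ether oxygen O4' lies between C3' (blocked by OMe) and C5'–H, the only free ortho position and the one activated by O4'; the gem-dimethyl carbon (C2 of ring D) holds the alkyne terminus over C5'.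
4. The propargyl ether comes from the 4'-phenol of 3'-methoxydaidzein, by copper-catalysed O-propargylation after MOM protection of the more acidic 7-OH.
5. The isoflavone comes from resorcinol and homovanillic acid in one pot. Ring order: A and B are bought, ring C (pyranone) forms in step 1, ring D in step 4.

Key step: step 4

Remark: the target has no stereocentre, so no step has to control configuration. Locants follow isoflavone numbering (rings A and C, primed locants for ring B); ring D is the dimethylpyran.

**Step 1**
Reactants: 1 resorcinol; 2 homovanillic acid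
Product: 5 7-hydroxy-3-(4-hydroxy-3-methoxyphenyl)-4H-chromen-4-one (3'-methoxydaidzein), via deoxybenzoin 3 (not isolated), via aminomethylene ketone 4 (not isolated)
Conditions: BF3·OEt2 (neat), 85 °C; then DMF, MsCl, 70 °C; then aq. NaOAc
Reagents that add atoms: N,N-dimethylformamide, CN(C)C=O
Why: BF3-mediated Friedel–Crafts C-acylation of resorcinol at C4 should give deoxybenzoin 3, whose boron-chelated enol is C-formylated by the Vilsmeier-type iminium salt from DMF and MsCl to aminomethylene ketone 4, which closes ring C by addition–elimination of the 2-hydroxyl with loss of dimethylamine (one-pot deoxybenzoin route to 7-hydroxyisoflavones).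

**Step 2**
Reactants: 5 7-hydroxy-3-(4-hydroxy-3-methoxyphenyl)-4H-chromen-4-one
Product: 6 3-(4-hydroxy-3-methoxyphenyl)-7-(methoxymethoxy)-4H-chromen-4-one
Conditions: MOMCl (1.05 equiv), K2CO3 (1.1 equiv), acetone, 0 °C to rt
Reagents that add atoms: chloromethyl methyl ether, COCCl
Why: Williamson-type O-alkylation with a slight excess of weak base should hit only the 7-OH, because this vinylogous carboxylic acid (para to the C4 carbonyl) is markedly more acidic than the guaiacol-type 4'-OH and is the one converted into the phenoxide.

**Step 3**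
Reactants: 6 3-(4-hydroxy-3-methoxyphenyl)-7-(methoxymethoxy)-4H-chromen-4-one
Product: 7 3-[3-methoxy-4-(2-methylbut-3-yn-2-yloxy)phenyl]-7-(methoxymethoxy)-4H-chromen-4-one
Conditions: 3-chloro-3-methylbut-1-yne, DBU, CuCl2·2H2O (1 mol%), MeCN, 0 °C to rt
Reagents that add atoms: 3-chloro-3-methylbut-1-yne, CC(C)(Cl)C#C
Why: Copper-catalysed propargylic substitution of the tertiary propargylic chloride (copper acetylide, then copper allenylidene attacked by the phenoxide at the tertiary carbon) is the standard way to aryl 1,1-dimethylpropargyl ethers and should tolerate the MOM acetal and the pyranone at 0 °C.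

**Step 4**
Reactants: 7 3-[3-methoxy-4-(2-methylbut-3-yn-2-yloxy)phenyl]-7-(methoxymethoxy)-4H-chromen-4-one
Product: 8 3-(8-methoxy-2,2-dimethyl-2H-chromen-6-yl)-7-(methoxymethoxy)-4H-chromen-4-one
Conditions: Ph3PAuNTf2 (5 mol%), CH2Cl2, 4 Å MS, rt
Reagents that add atoms: none
Why: Cationic monovalent gold coordinates the terminal alkyne, C5' of ring B (ortho to the tethering O4') attacks the alkyne terminus anti to gold in a Friedel–Crafts manner, and rearomatisation of the Wheland intermediate followed by protodeauration of the vinylgold species gives the C3=C4 double bond and frees the catalyst. The closest known reaction type is the gold-catalysed intramolecular hydroarylation (cycloisomerisation) of aryl 1,1-dimethylpropargyl ethers to 2,2-dimethyl-2H-chromenes. Ring D is closed in the 6-endo-dig mode by the bond between C5' of ring B (chromene C4a) and the former alkyne terminus (chromene C4). No stereocentre is formed. The step needs site selectivity on ring B and 6-endo over 5-exo selectivity: the first is secured because O4' has only one free ortho position (C3' carries OMe), the second because the unhindered CH terminus is reached through an unstrained six-membered transition state while the internal carbon is shielded by the gem-dimethyl group, which also favours the folded conformer (Thorpe–Ingold effect). Ring A, the pyranone double bond and the MOM acetal are poor nucleophiles towards the gold–alkyne complex and should stay untouched.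

**Step 5**
Reactants: 8 3-(8-methoxy-2,2-dimethyl-2H-chromen-6-yl)-7-(methoxymethoxy)-4H-chromen-4-one
Product: 9 7-hydroxy-3-(8-methoxy-2,2-dimethyl-2H-chromen-6-yl)-4H-chromen-4-one
Conditions: HCl (2 M in MeOH), 40 °C
Reagents that add atoms: none
Why: Acid-catalysed transacetalisation with methanol should cleave the phenolic MOM ether at a temperature at which the aryl methyl ether, the pyranone and the chromene double bond of ring D are stable.

**Compound list**
1 | resorcinol (benzene-1,3-diol) | Oc1cccc(O)c1 | starting material
2 | homovanillic acid (2-(4-hydroxy-3-methoxyphenyl)acetic acid) | COc1cc(CC(=O)O)ccc1O | starting material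
3 | 1-(2,4-dihydroxyphenyl)-2-(4-hydroxy-3-methoxyphenyl)ethan-1-one (deoxybenzoin) | COc1cc(CC(=O)c2ccc(O)cc2O)ccc1O | intermediate (not isolated)
4 | (E)-1-(2,4-dihydroxyphenyl)-3-(dimethylamino)-2-(4-hydroxy-3-methoxyphenyl)prop-2-en-1-one (aminomethylene ketone) | COc1cc(\C(C(=O)c2ccc(O)cc2O)=C/N(C)C)ccc1O | intermediate (not isolated)
5 | 7-hydroxy-3-(4-hydroxy-3-methoxyphenyl)-4H-chromen-4-one (3'-methoxydaidzein) | COc1cc(-c2coc3cc(O)ccc3c2=O)ccc1O | intermediate
6 | 3-(4-hydroxy-3-methoxyphenyl)-7-(methoxymethoxy)-4H-chromen-4-one | COCOc1ccc2c(c1)occ(-c1ccc(O)c(OC)c1)c2=O | intermediate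
7 | 3-[3-methoxy-4-(2-methylbut-3-yn-2-yloxy)phenyl]-7-(methoxymethoxy)-4H-chromen-4-one | COCOc1ccc2c(c1)occ(-c1ccc(OC(C)(C)C#C)c(OC)c1)c2=O | intermediate
8 | 3-(8-methoxy-2,2-dimethyl-2H-chromen-6-yl)-7-(methoxymethoxy)-4H-chromen-4-one | COCOc1ccc2c(c1)occ(-c1cc(OC)c3OC(C)(C)C=Cc3c1)c2=O | intermediate
9 | 7-hydroxy-3-(8-methoxy-2,2-dimethyl-2H-chromen-6-yl)-4H-chromen-4-one (CNP0202267.0) | COc1cc(-c2coc3cc(O)ccc3c2=O)cc2c1OC(C)(C)C=C2 | target

**Total step count:** 5
**Longest linear sequence:** 5 steps (from 1 and 2 to 9)

**Steps most likely to fail**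

Step 4 (key step). What may go wrong: ring closure in the 5-exo mode, gold-induced ionisation of the tertiary propargylic C–O bond with loss of the C5 unit, hydration of the alkyne by adventitious water, or slow turnover because the pyranone carbonyl binds the cationic catalyst. Fallback: a catalyst-free pericyclic route that makes the same bond by another mechanism. It sets out from 7, which is heated in N,N-diethylaniline at 185 °C. Aromatic propargyl Claisen rearrangement should give the allenyl cyclohexadienone F1, which enolises to the ortho-allenylphenol F2. A 1,5-hydrogen shift then gives the (Z)-ortho-quinone methide F3, and oxa-6π electrocyclisation closes ring D. None of these three is isolated, and the fallback comes back to the route at 8.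

Step 2. What may go wrong: loss of site selectivity, with alkylation of the 4'-OH or of both hydroxyls. Fallback: the two phenols are differentiated by selective deacylation instead of selective alkylation. It sets out from 5. Ac2O in pyridine should give the 7,4'-diacetate F4. PhSH and imidazole in NMP at rt should remove only the 7-O-acetyl group, the ester of the more acidic phenol being the better acyl donor, and give the 4'-acetate F5. MOMCl, i-Pr2NEt in CH2Cl2 should give the MOM ether acetate F6. K2CO3 in MeOH at rt then cleaves the remaining aryl acetate, and the fallback comes back to the route at 6.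

Step 1. What may go wrong: partial O-demethylation by hot BF3·OEt2, sulfonylation of phenols by MsCl, or incomplete formylative ring closure in the one-pot sequence. Fallback: the C3–C1' bond is made by cross-coupling instead of the deoxybenzoin route. It sets out from 1. Nencki acetylation (AcOH, ZnCl2, 140 °C) should give 2,4-dihydroxyacetophenone F7. MOMCl, K2CO3 in acetone protects only the non-chelated 4-OH and should give the MOM ether F8. DMF-DMA at 90 °C should give the enaminone F9. I2, pyridine in CHCl3 at rt closes ring C with iodination to the 3-iodochromone F10. Suzuki–Miyaura coupling with commercial 2-methoxy-4-(4,4,5,5-tetramethyl-1,3,2-dioxaborolan-2-yl)phenol (COc1cc(B2OC(C)(C)C(C)(C)O2)ccc1O), PdCl2(dppf), Na2CO3, dioxane/H2O, 80 °C (zerovalent palladium formed in situ) should give 6 directly. The fallback comes back to the route at 6 and so also bypasses step 2.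

**Further compounds**
F1 | step 4 | 3-[5-methoxy-3-(3-methylbuta-1,2-dien-1-yl)-4-oxocyclohexa-1,5-dien-1-yl]-7-(methoxymethoxy)-4H-chromen-4-one (racemic, not isolated) | COCOc1ccc2c(c1)occ(C1=CC(C=C=C(C)C)C(=O)C(OC)=C1)c2=O
F2 | step 4 | 3-[4-hydroxy-3-methoxy-5-(3-methylbuta-1,2-dien-1-yl)phenyl]-7-(methoxymethoxy)-4H-chromen-4-one (not isolated) | COCOc1ccc2c(c1)occ(-c1cc(OC)c(O)c(C=C=C(C)C)c1)c2=O
F3 | step 4 | 3-[(3Z)-5-methoxy-3-(3-methylbut-2-en-1-ylidene)-4-oxocyclohexa-1,5-dien-1-yl]-7-(methoxymethoxy)-4H-chromen-4-one (not isolated) | COCOc1ccc2c(c1)occ(C1=C/C(=C/C=C(C)C)C(=O)C(OC)=C1)c2=O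
F4 | step 2 | 4-(7-acetoxy-4-oxo-4H-chromen-3-yl)-2-methoxyphenyl acetate | CC(=O)Oc1ccc2c(c1)occ(-c1ccc(OC(C)=O)c(OC)c1)c2=O
F5 | step 2 | 4-(7-hydroxy-4-oxo-4H-chromen-3-yl)-2-methoxyphenyl acetate | COc1cc(-c2coc3cc(O)ccc3c2=O)ccc1OC(C)=O
F6 | step 2 | 2-methoxy-4-[7-(methoxymethoxy)-4-oxo-4H-chromen-3-yl]phenyl acetate | COCOc1ccc2c(c1)occ(-c1ccc(OC(C)=O)c(OC)c1)c2=O
F7 | step 1 | 1-(2,4-dihydroxyphenyl)ethan-1-one | CC(=O)c1ccc(O)cc1O
F8 | step 1 | 1-[2-hydroxy-4-(methoxymethoxy)phenyl]ethan-1-one | COCOc1ccc(C(C)=O)c(O)c1
F9 | step 1 | (E)-3-(dimethylamino)-1-[2-hydroxy-4-(methoxymethoxy)phenyl]prop-2-en-1-one | COCOc1ccc(C(=O)/C=C/N(C)C)c(O)c1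
F10 | step 1 | 3-iodo-7-(methoxymethoxy)-4H-chromen-4-one | COCOc1ccc2c(c1)occ(I)c2=O
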